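**Retrosynthetic overview**
- The target comes from a cyclohexa-2,4-dienol dibenzoate by one-flask hydroxyl-directed epoxidation and trans opening with water; this sets the last two carbinol centres.
- The only ring is closed by ring-closing metathesis of an acyclic (Z)-triene, obtained by cis-semireduction of an enyne.
- The enyne diol dibenzoate comes from a new iridium-catalysed reductive coupling of an acetylenic ketone with a 1-benzoyloxyallyl donor; this forms the C–C bond between the tertiary carbinol and the benzoyloxy-bearing carbon and sets both stereocentres.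
- The ketone comes from a Weinreb amide and an enyne made by Sonogashira coupling; the allyl donor comes from allyl benzoate and NBS.
- Both benzoates come from benzaldehyde by NHC-catalysed oxidative esterification of small alcohols.

The sense of induction of SEGPHOS in step 6 is established in the first run, and the ligand enantiomer is chosen to deliver 12.

**Step 1**
Reactants: 1 benzaldehyde; 2 2-hydroxy-N-methoxy-N-methylacetamide
Product: 3 2-[methoxy(methyl)amino]-2-oxoethyl benzoate
Conditions: 1 (1.1 equiv), 1,4-dimethyl-4H-1,2,4-triazol-1-ium iodide (5 mol%), DBU (20 mol%), 3,3',5,5'-tetra-tert-butyl-4,4'-diphenoquinone (1.05 equiv), THF, rt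
Reagents that add atoms: none
Why: NHC-catalysed oxidative esterification, in which the Breslow intermediate of benzaldehyde is oxidised by the quinone to an acyl azolium that acylates the primary alcohol; no stereocentre is formed.

**Step 2**
Reactants: 4 ethynyltrimethylsilane; 5 bromoethene
Product: 6 (but-3-en-1-yn-1-yl)trimethylsilane
Conditions: Pd(PPh3)2Cl2 (2 mol%), CuI (4 mol%), Et3N, THF, 0 °C to rt
Reagents that add atoms: none
Why: Sonogashira coupling, in which zerovalent palladium adds to the vinyl bromide and the copper acetylide transmetalates, giving the silyl-capped enyne without any stereocentre.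

**Step 3**
Reactants: 6 (but-3-en-1-yn-1-yl)trimethylsilane; 3 2-[methoxy(methyl)amino]-2-oxoethyl benzoate
Product: 8 2-oxohex-5-en-3-yn-1-yl benzoate, via lithium but-3-en-1-yn-1-ide 7 (not isolated)
Conditions: 6, MeLi·LiBr, THF, 0 °C to rt; then 3, −78 to −40 °C; aq. NH4Cl
Reagents that add atoms: none
Why: Weinreb ketone synthesis, in which methyllithium cleaves the C–Si bond and the lithium acetylide adds to the chelating N-methoxy-N-methyl amide faster than to the conjugated benzoate, the tetrahedral chelate collapsing to the ynone only on quench.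

**Step 4**
Reactants: 9 prop-2-en-1-ol; 1 benzaldehyde
Product: 10 prop-2-en-1-yl benzoate
Conditions: 1 (1.1 equiv), 1,4-dimethyl-4H-1,2,4-triazol-1-ium iodide (5 mol%), DBU (20 mol%), 3,3',5,5'-tetra-tert-butyl-4,4'-diphenoquinone (1.05 equiv), THF, rt
Reagents that add atoms: none
Why: NHC-catalysed oxidative esterification as in step 1, acylating the primary allylic alcohol through the acyl azolium.

**Step 5**
Reactants: 10 prop-2-en-1-yl benzoate
Product: 11 3-bromoprop-1-en-1-yl benzoate
Conditions: NBS (1.05 equiv), AIBN (3 mol%), PhCF3, 80 °C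
Reagents that add atoms: N-bromosuccinimide, O=C1CCC(=O)N1Br
Why: Wohl–Ziegler bromination, in which hydrogen is abstracted from the allylic carbon next to oxygen and bromine is transferred to the far end of the allyl radical, giving the conjugated enol ester as an E/Z mixture.

**Step 6**
Reactants: 8 2-oxohex-5-en-3-yn-1-yl benzoate; 11 3-bromoprop-1-en-1-yl benzoate
Product: 12 (3S,4R)-4-[(benzoyloxy)methyl]-4-hydroxyocta-1,7-dien-5-yn-3-yl benzoate
Conditions: [Ir(cod)Cl]2 (2.5 mol%), SEGPHOS [5,5'-bis(diphenylphosphino)-4,4'-bi-1,3-benzodioxole] (5 mol%, enantiomer giving the 3S,4R adduct), 4-cyano-3-nitrobenzoic acid (10 mol%), Cs2CO3 (20 mol%), 11 (E/Z mixture, 2 equiv), i-PrOH (2 equiv), K3PO4 (1.2 equiv), THF, 60 °C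
Reagents that add atoms: none
Why: Proposed new method: the anionic monovalent iridium C,O-benzoate complex should ionise the allylic C–Br bond of either isomer of 11 to a trivalent (E)-(1-benzoyloxy)allyliridium, the species that acrolein-derived gem-dibenzoates give, which adds to the ynone through a closed chair transition state with the slim alkynyl group axial and CH2OBz equatorial, so the new C–C bond carries 3-OBz and 4-OH anti while the chiral bisphosphine selects the ketone face (3S,4R) and 2-propanol returns the metal to the monovalent state by β-hydride elimination to acetone; the closest known reactions are the iridium-catalysed anti-(α-acyloxy)allylation of aldehydes with allylic gem-dicarboxylates and the 2-propanol-mediated iridium-catalysed allylation of acetylenic ketones with allyl acetate (Krische allylation), which have not been combined and have not used a 3-halopropenyl ester as donor.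

**Step 7**
Reactants: 12 (3S,4R)-4-[(benzoyloxy)methyl]-4-hydroxyocta-1,7-dien-5-yn-3-yl benzoate
Product: 13 (3S,4R,5Z)-4-[(benzoyloxy)methyl]-4-hydroxyocta-1,5,7-trien-3-yl benzoate
Conditions: Zn dust activated with Cu(OAc)2 and AgNO3, MeOH–H2O–THF, 35 °C
Reagents that add atoms: none
Why: Boland reduction, in which activated zinc reduces only the conjugated, hydroxyl-flanked triple bond to the (Z)-alkene and leaves the isolated alkenes, the esters and both stereocentres untouched.

**Step 8**
Reactants: 13 (3S,4R,5Z)-4-[(benzoyloxy)methyl]-4-hydroxyocta-1,5,7-trien-3-yl benzoate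
Product: 14 [(1R,6S)-6-(benzoyloxy)-1-hydroxycyclohexa-2,4-dien-1-yl]methyl benzoate
Conditions: second-generation Grubbs catalyst (H2IMes)(PCy3)Cl2Ru=CHPh (5 mol%), CH2Cl2 (5 mM), 40 °C
Reagents that add atoms: none
Why: Ring-closing metathesis between the vinyl group and the terminal alkene of the (Z)-diene, which can only close the six-membered ring (the alternative would be a cyclobutene) and releases ethene, with no change at the stereocentres.

**Step 9**
Reactants: 14 [(1R,6S)-6-(benzoyloxy)-1-hydroxycyclohexa-2,4-dien-1-yl]methyl benzoate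
Product: 16 [(1S,2S,5R,6S)-2-(benzoyloxy)-1,5,6-trihydroxycyclohex-3-en-1-yl]methyl benzoate, via epoxy alcohol 15 (not isolated)
Conditions: mCPBA (1.1 equiv), CH2Cl2–aq. phosphate buffer (pH 8), 0 °C; crude epoxide, HClO4 (cat.), THF–H2O, 0 °C to rt
Reagents that add atoms: mCPBA (3-chloroperoxybenzoic acid), OOC(=O)c1cccc(Cl)c1; water, O
Why: Henbest-directed Prilezhaev epoxidation, in which the tertiary allylic hydroxyl delivers the peracid to its own face of the adjacent alkene (the other alkene is deactivated by the allylic benzoate), followed by acid-catalysed attack of water at the allylic epoxide carbon with inversion, so 6-OH ends cis to 1-OH and 5-OH trans to 6-OH (5R,6S).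

**Compound list**
1 | benzaldehyde | O=Cc1ccccc1 | starting material
2 | 2-hydroxy-N-methoxy-N-methylacetamide | CON(C)C(=O)CO | starting material
3 | 2-[methoxy(methyl)amino]-2-oxoethyl benzoate | CON(C)C(=O)COC(=O)c1ccccc1 | intermediate
4 | ethynyltrimethylsilane | C#C[Si](C)(C)C | starting material
5 | bromoethene (vinyl bromide) | C=CBr | starting material
6 | (but-3-en-1-yn-1-yl)trimethylsilane | C=CC#C[Si](C)(C)C | intermediate
7 | lithium but-3-en-1-yn-1-ide | [Li]C#CC=C | intermediate
8 | 2-oxohex-5-en-3-yn-1-yl benzoate | O=C(COC(=O)c1ccccc1)C#CC=C | intermediate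
9 | prop-2-en-1-ol (allyl alcohol) | C=CCO | starting material
10 | prop-2-en-1-yl benzoate (allyl benzoate) | C=CCOC(=O)c1ccccc1 | intermediate
11 | 3-bromoprop-1-en-1-yl benzoate (E/Z mixture) | BrCC=COC(=O)c1ccccc1 | intermediate
12 | (3S,4R)-4-[(benzoyloxy)methyl]-4-hydroxyocta-1,7-dien-5-yn-3-yl benzoate | O=C(OC[C@@](C#CC=C)(O)[C@@H](OC(=O)c1ccccc1)C=C)c1ccccc1 | intermediate
13 | (3S,4R,5Z)-4-[(benzoyloxy)methyl]-4-hydroxyocta-1,5,7-trien-3-yl benzoate | O=C(OC[C@@](/C=C\C=C)(O)[C@@H](OC(=O)c1ccccc1)C=C)c1ccccc1 | intermediate
14 | [(1R,6S)-6-(benzoyloxy)-1-hydroxycyclohexa-2,4-dien-1-yl]methyl benzoate | O=C(OC[C@@]1(O)[C@@H](OC(=O)c2ccccc2)C=CC=C1)c1ccccc1 | intermediate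
15 | [(1S,2R,3S,6S)-3-(benzoyloxy)-2-hydroxy-7-oxabicyclo[4.1.0]hept-4-en-2-yl]methyl benzoate | O=C(OC[C@@]1(O)[C@@H](OC(=O)c2ccccc2)C=C[C@@H]2O[C@H]12)c1ccccc1 | intermediate
16 | [(1S,2S,5R,6S)-2-(benzoyloxy)-1,5,6-trihydroxycyclohex-3-en-1-yl]methyl benzoate | O=C(OC[C@@]1(O)[C@@H](OC(=O)c2ccccc2)C=C[C@@H](O)[C@@H]1O)c1ccccc1 | target

**Step count and risks**
Total step count: 9. Longest linear sequence: 6 steps (steps 1, 3, 6, 7, 8, 9; the branches 2, 3, 6, 7, 8, 9 and 4, 5, 6, 7, 8, 9 are equally long).

The three steps most likely to fail are steps 6, 3 and 9.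

Step 6 (new coupling) may fail through solvolysis of 11, reduction of the ynone, or poor enantiocontrol. The fallback sets out from 8 and 11 and comes back at 12. Stoichiometric CrCl2 (divalent chromium) in THF at 0 °C gives the Barbier-type α-acyloxyallylation that is known for 3-bromopropenyl esters and is anti-selective through the same chair arrangement. This delivers the racemic anti adduct, that is 12 together with its enantiomer (3R,4S)-4-[(benzoyloxy)methyl]-4-hydroxyocta-1,7-dien-5-yn-3-yl benzoate F4. The two are separated by preparative HPLC on a chiral stationary phase, and 12 enters step 7.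

Step 3 may fail because the acetylide attacks or deprotonates next to the benzoate. The fallback sets out from 10 and 6 and comes back at 8. Ozonolysis of 10 (O3, CH2Cl2, −78 °C; Me2S) gives 2-oxoethyl benzoate F1. Desilylation of 6 (K2CO3, MeOH) gives but-1-en-3-yne F2, which is swept into toluene. Alkynylation of F1 with F2 under Zn(OTf)2 and Et3N, with no strong base and no lithium alkoxide that could shift the benzoyl group, gives racemic 2-hydroxyhex-5-en-3-yn-1-yl benzoate F3. Dess–Martin oxidation of F3 gives 8.

Step 9 may fail through 1,4-opening, benzoyl migration or dehydration to the arene under aqueous acid. The fallback sets out from 14 and comes back at 16. Epoxide 15 is isolated after the buffered peracid step. It is then opened at the allylic carbon with inversion by buffered formic acid (HCO2H, HCO2Na, THF, 0 °C) to give [(1S,2S,5R,6S)-2-(benzoyloxy)-5-(formyloxy)-1,6-dihydroxycyclohex-3-en-1-yl]methyl benzoate F5. The formate alone is then cleaved with aqueous KHCO3 in MeOH at 0 °C, which leaves the benzoates intact and gives 16.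

**Further compounds**
F1 | step 3 | 2-oxoethyl benzoate | O=CCOC(=O)c1ccccc1
F2 | step 3 | but-1-en-3-yne | C=CC#C
F3 | step 3 | 2-hydroxyhex-5-en-3-yn-1-yl benzoate (racemic) | OC(COC(=O)c1ccccc1)C#CC=C
F4 | step 6 | (3R,4S)-4-[(benzoyloxy)methyl]-4-hydroxyocta-1,7-dien-5-yn-3-yl benzoate | O=C(OC[C@](C#CC=C)(O)[C@H](OC(=O)c1ccccc1)C=C)c1ccccc1
F5 | step 9 | [(1S,2S,5R,6S)-2-(benzoyloxy)-5-(formyloxy)-1,6-dihydroxycyclohex-3-en-1-yl]methyl benzoate | O=C(OC[C@@]1(O)[C@@H](OC(=O)c2ccccc2)C=C[C@@H](OC=O)[C@@H]1O)c1ccccc1
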